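The constants of the suspected steps are not given, but two times can be read from the amber run by working with the fraction of starting material left and not the fraction made.

| flask | starting material | second substrate | coupling partner | free catalyst | remark | time |
|---|---|---|---|---|---|---|
| amber | 0.10 M | 0.20 M | 0.26 M | 2.6 mM | run made earlier |  |
| Sunday's | 0.10 M | 0.200 M | 0.150 M | 2.6 mM |  | 40 min |
| Saturday's | 0.10 M | 0.200 M | 0.220 M | 2.6 mM |  | 40 min |

- amber (time / min: starting material / %, target / %, catalyst intermediate A / %): 2.00: 93, 6, 0; 5.00: 83, 8, 0; 10.0: 71, 17, 0; 15.0: 54, 24, 0; 20.0: 53, 26, 0; 30.0: 38, 36, 0

(readings scatter by 2 percentage points)

- a species is counted by the starting material in it: one homo dimer counts as two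
- on the list of suspects stand: coupling partner + catalyst intermediate A -> free catalyst + target; second substrate + free catalyst <-> catalyst intermediate B; starting material + free catalyst <-> catalyst intermediate A; coupling partner + catalyst intermediate B -> free catalyst + second product; 2 starting material -> homo dimer

1. which of these there is most of at the end, counted by the starting material in it, Sunday's (starting material / target / catalyst intermediate A)
2. which of these there is most of at the end, counted by the starting material in it, Saturday's (starting material / target / catalyst intermediate A)
3. amount of the one of these that there is most of at the end, in percent of the starting material charged, Sunday's
4. amount of the one of these that there is most of at the end, in percent of the starting material charged, Saturday's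

Target forms when coupling partner meets catalyst intermediate A, so its rate is taken as proportional to partner and to the fraction left, while homo dimer takes two starting material, so the missing part is taken to go with the square of that fraction. By trapezia up to 30.0 min, the amber run's area under the fraction left reads 18.8 min, and the area under its square 12.7 min. Dividing by the 36 % of target and the 26.0 % missing gives a target time of 52.1 min and a dimer time of 48.9 min. The split number, dimer time over target time, a kind of selectivity factor, reads 0.939 in the amber run, and it is taken to scale with the partner charge, the target time being taken as inversely proportional to that charge and the dimer time as unchanged.

Let E be the exponential of minus time over target time. With both times held constant through a run, the fraction left is then E over one plus (one minus E) over the split number, and target is the split number times the logarithm of one plus (one minus E) over it. By this reckoning Sunday's, with split number 0.542 and E 0.642, leaves 38.7 % starting material, more than its 27.5 % target. By the same reckoning Saturday's, with split number 0.794 and E 0.522, gives 37.4 % target against 32.6 % starting material, a margin of 4.8 percentage points with readings scattered by 2 points.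

The forecast, whose numbers differ from this reckoning, chose starting material for Sunday's at 40 % (35 % to 46 %) and target for Saturday's at 36 % (31 % to 41 %), warning that “partner lost to the second-product route would shift it towards starting material”.

The flask gives starting material at 37.4 % on Sunday's, and target at 37.3 % on Saturday's, with starting material at 31.6 %, so the forecast held.

    coupling partner + catalyst intermediate A → free catalyst + target (k = 17.0 M⁻¹ min⁻¹)
    second substrate + free catalyst ⇌ catalyst intermediate B (K = 2.40 M⁻¹, k = 110 M⁻¹ min⁻¹)
    starting material + free catalyst ⇌ catalyst intermediate A (K = 3.70 M⁻¹, k = 87.0 M⁻¹ min⁻¹)
    coupling partner + catalyst intermediate B → free catalyst + second product (k = 4.50 M⁻¹ min⁻¹)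
    2 starting material → homo dimer (k = 0.110 M⁻¹ min⁻¹)

On Saturday's, at 40.0 min, catalyst intermediate A is made at 0.993 of the rate at which it is used up, each step taken net. Saturday's holds 0.0235 M of second product there, with 72.4 % of its partner free, against 71 % on Sunday's. With 0.088 M of partner in Saturday's flask, the split number is 0.318 and E 0.771, giving 44.8 % starting material and 17.2 % target; that flask gives 43.3 % and 17.5 %.

(All runs were generated by integration for an exercise, and the scatter is random.)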